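## Structural features

The target is one cyclohexane ring (the quinic acid core, C1–C6, with the carboxyl carbon C7 on C1) that carries five oxygen functions and no carbon substituent other than C7. C1 is a quaternary centre bearing the carboxyl group and a tertiary (E)-caffeate, and the C2 and C6 methylenes insulate it from the other three stereocentres. C3, C4 and C5 are contiguous carbinol centres: O3 (the second caffeate) and O4 are cis, O4 and O5 are trans, and O1, O3 and O4 lie on one ring face while C7 and O5 lie on the other. The fragile parts are the two catechols (easily oxidised), the two conjugated ester alkenes (they would compete in any alkene oxidation), and the O3 ester, which can migrate to the cis-vicinal O4. The real difficulty is not the skeleton but the configuration of quaternary C1 relative to C5, and the acylation of the two least accessible hydroxyls (tertiary O1, axial O3) while O4 and O5 stay free. C7 and O5 are cis and can be tied into a γ-lactone bridge, which masks both, inverts the chair so that O3 becomes equatorial and O4 axial, and covers one ring face. The key step exploits the cis O3/O4 pair on the adjacent ring carbons C3 and C4: it is the retron of a C3=C4 double bond in the carbocycle, and opening the ring there leaves a 1,7-diene holding only C1 and C5, which ring-closing metathesis closes again.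

## Logic of the disconnections

24 back to 23. The O5–C7 bond is re-formed and the four phenolic hydroxyls are capped as acetates. The lactone hides O5 and C7 in one group and differentiates O3 from O4, so 24 needs no protecting group on its free hydroxyls or its acid. The forward step must cleave four aryl acetates and a strained γ-lactone in aqueous acid while two conjugated esters survive and do not migrate.

23 back to 22 and 20. The O3–C(acyl) bond is cut. It is cut last among the ester bonds because in the lactone chair O3 is equatorial and O4 axial, so O4 needs no protecting group. The forward step needs kinetic site selectivity and no O3→O4 migration.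

22 back to 21, and 21 back to 17 and 20. The isopropylidene acetal is restored on O3/O4 and the O1–C(acyl) bond is cut. Tertiary O1 needs forcing, nucleophile-catalysed acylation that a free secondary hydroxyl would not survive; one acetal across the cis pair is the cheapest mask. 17 then has a single free hydroxyl. The forward steps are acylation of a tertiary α-hydroxy lactone and an acetal hydrolysis that spares aryl acetates and lactone.

20 back to 19 and 19 back to 18. The C–Cl bond and the two phenolic O–acetyl bonds are cut. The acyl donor is used twice, so it is made once; the acetates must withstand acid chloride formation and both acylations.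

17 back to 16, and 16 back to 15. The acetal C–O bonds and then the C3–O3 and C4–O4 bonds are cut, returning the cis diol to the C3=C4 alkene. A cis-vicinal diol calls for syn-dihydroxylation, and the O5–C7 bridge of 15 covers one face. Two stereocentres disappear; 15 holds only C1 and C5. The oxidation must be fully face-selective and must precede the introduction of any cinnamate alkene.

15 back to 14. The O5–C7 bond is cut. The forward lactonisation needs O5 cis to the ester, so it also sorts out any C5 epimer. It must run by acyl substitution with the C5–O bond intact: ionisation at C5 would give an allyl cation that is symmetric about C1 and would erase the configuration.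

14 back to 13 (key disconnection). The C3=C4 bond is cut, opening the only ring to an acyclic 1,7-diene whose stereocentres, C1 and C5, can be set on an open chain. The forward step needs cyclisation in preference to oligomerisation and a catalyst that tolerates a tertiary and a secondary allylic hydroxyl. The design of 13 is kept but tightened: as a γ-hydroxy ester it can close to a monocyclic lactone, so it is made under buffered conditions and cyclised without storage.

13 back to 12. The C5–H bond is cut, returning the carbinol to a ketone. The C1 hydroxyl, in a 1,3-relationship, can deliver hydride intramolecularly. The demand is that the allyl group and not the ester sits equatorial on C1 in the delivery chair.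

12 back to 9 and 10; 9 back to 8; 8 back to 6 and 7. The C4–C5 bond is cut between a vinyl nucleophile and an acyl equivalent that cannot over-add. The amide is installed while the acetal still masks O1 and C7, and the acetal is opened only afterwards, so the two carboxyl groups are never both free or both esters. The forward addition must prefer the amide over the ester on the quaternary carbon, and the vinyl ketone must be handled cold and briefly.

6 back to 3 and 4; 3 back to 1 and 2. The C1–C2 bond is cut, then the acetal. The stereocentre of 1 is stored in the acetal carbon while C1 is planar, and is returned when 4 enters anti to the tert-butyl group. The quaternary C1 thus comes from the chiral pool with retention.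

## Other disconnections considered

Alternative 1: The cut removes C7 and the O1 acyl group together (the C1–C7 and O1–C(acyl) bonds). It leads back to the C1 ketone A2, which degradation of (−)-quinic acid A1 would supply, the MOM-protected acid A3 and the convertible isocyanide A4. Forward, a Passerini three-component reaction would give the α-acyloxy amide A5: the isocyanide carbon adds to the acid-activated ketone, the carboxylate traps the nitrilium ion, and an acyl shift places the caffeoyl unit on O1. The N-cyclohexenyl amide is hydrolysed later.
- In its favour: C3, C4 and C5 come ready-made from A1; the tertiary ester, the hardest bond to make by acylation, forms during C–C bond formation; three large fragments are joined at once.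
- Against it here: C1 is a new quaternary centre with no controlling element. The target needs the new C–C bond equatorial and the acyloxy group axial (syn-axial to the O3 ester), whereas a slim isocyanide would be expected to enter axially. A2 is a β-acyloxy ketone that can lose its O3 ester by E1cB elimination, ketones are slow Passerini partners, and unmasking the amide needs acid that must spare both cinnamates.
- Comparison: on structure alternative 1 is the better, since it keeps three of four stereocentres from a pool compound and does not rebuild a ring that A1 already contains. On mechanism the chosen plan is the better, because its C1 is transferred from 1 with a predictable sense. On step economy alternative 1 is at least the equal and probably shorter, and it is the better in avoiding acylation of a tertiary alcohol.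

Alternative 2: The cut runs through C1–C6 and C2–C3, a retro-Diels–Alder opening to the dienophile A6 and buta-1,3-diene A7. Forward, a chiral primary ammonium salt would activate A6 as its iminium ion and the [4+2] cycloaddition would give the aldehyde A8. C1 is set by the catalyst and O1 already carries a latent caffeate (a later Horner–Wadsworth–Emmons olefination completes the cinnamate). The alkene of A8 maps onto C4=C5. Oxidation of the aldehyde, halolactonisation onto C5 and elimination would give A9, the O1-acylated analogue of 15, and the same lactone-controlled dihydroxylation would follow.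
- In its favour: catalytic and asymmetric; ring and C1 formed in one step from very simple partners; no tertiary-alcohol acylation.
- Against it here: A7 is a gas and the least reactive and least biased of dienes, so enantioselectivity rests wholly on the catalyst. The acidic phosphonoacetate methylene and the basic phosphoryl oxygen of A6 may interfere with ammonium catalysis. The phosphonate must survive the osmylation and be olefinated on a base-sensitive α-acyloxy lactone.
- Comparison: on structure the two plans are equal from A9/15 onward. On mechanism the chosen plan has the more secure C1, but alternative 2 fixes C5 unambiguously by lactonisation and is the better there. On step economy alternative 2 is clearly the better: about four steps to A9 against eight to 15.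

Alternative 3: The cut is the C1–C2 bond, a retro-aldol opening to the acyclic 2,6-diketo ester A11. Its C4 and C5 oxygens come from D-tartaric acid A10; the (S,S) enantiomer is the one that matches the target. Forward, the C2 methyl ketone would form an enamine with a secondary amine and a carboxylic acid, and add to the C1 keto group of the α-keto ester, closing the ring to A12. The C3 ketone would then be reduced from the equatorial side to the axial alcohol, and O1 and O3 acylated together.
- In its favour: it mirrors the enzymatic ring closure of the shikimate pathway, takes C4 and C5 from the pool and needs no osmium. Because O4 and O5 are masked from the start, both caffeates can be introduced in one operation — a protecting-group logic better than that of the chosen plan.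
- Against it here: the acetonide is trans-fused to the ring being formed, which strains the chair transition state. The C6 methylene of the α-keto ester is more acidic than the methyl ketone, and its enol or enamine can expel the C5 oxygen or act as the nucleophile. C1 depends on aldol diastereoselectivity, A12 can dehydrate, and the less common tartrate enantiomer is needed.
- Comparison: on structure the plans are equal in taking two centres from a pool compound, and alternative 3 is the better in having three oxygens in place at ring closure. On mechanism the chosen plan is the better: its ring closure has no chemo-, regio- or diastereoselectivity to control. On step economy alternative 3 is probably shorter and the better.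

Key step: step 7

Remark: quinic acid numbering (C7 = carboxyl carbon, O5 = the oxygen cis to C7) is used for all intermediates; the configurations of 1, 13 and 14 were checked against 24 and stand as written, the two hydroxyls of 13 being anti along the ring-forming chain allyl–C1–C6–C5–vinyl (syn along the ester chain), and 20 is made fresh from 18.

Step 1
Reactants: 1 L-malic acid [(2S)-2-hydroxybutanedioic acid]; 2 pivalaldehyde (2,2-dimethylpropanal)
Product: 3 2-[(2S,4S)-2-tert-butyl-5-oxo-1,3-dioxolan-4-yl]acetic acid (cis; tert-butyl and CH2CO2H on the same face)
Conditions: TsOH·H2O (cat.), H2SO4 (cat.), pentane, reflux, water separator; recrystallisation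
Reagents that add atoms: pivalaldehyde (2), CC(C)(C)C=O
Why: Acid-catalysed acetalisation of the α-hydroxy acid unit to a 1,3-dioxolan-4-one with azeotropic removal of water; the five-membered acetal-lactone is preferred over the six-membered one through the β-carboxyl, and the cis isomer is the thermodynamic, crystalline one, so the configuration of 1 is copied into the acetal carbon.

Step 2
Reactants: 3; 4 allyl bromide (3-bromoprop-1-ene)
Product: 6 2-[(2S,4S)-4-allyl-2-tert-butyl-5-oxo-1,3-dioxolan-4-yl]acetic acid, via dilithium enolate 5 (not isolated)
Conditions: LiN(SiMe3)2 (2.2 equiv), THF, −78 °C; then 4, −78 → −20 °C; aq. HCl work-up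
Reagents that add atoms: allyl bromide (4), C=CCBr
Why: Enolate alkylation under self-regeneration of stereocentres: the second equivalent of base removes the ring C–H, the planar enolate 5 is shielded on one face by the tert-butyl group, and 4 enters anti to it, on the face the hydrogen occupied, so C1 is formed with overall retention (SN2 on an allylic bromide).

Step 3
Reactants: 6; 7 N,O-dimethylhydroxylamine hydrochloride
Product: 8 2-[(2S,4S)-4-allyl-2-tert-butyl-5-oxo-1,3-dioxolan-4-yl]-N-methoxy-N-methylacetamide
Conditions: EDC·HCl (1.2 equiv), HOBt (cat.), N-methylmorpholine (1.1 equiv), CH2Cl2, 0 °C → rt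
Reagents that add atoms: N,O-dimethylhydroxylamine hydrochloride (7), CNOC.Cl
Why: Carbodiimide-mediated amide coupling (Weinreb amide formation); the acetal-lactone has no free hydroxyl and its carbonyl is flanked by a quaternary carbon, so the weakly nucleophilic amine acylates only at the activated side-chain carboxyl.

Step 4
Reactants: 8
Product: 9 methyl (2S)-2-hydroxy-2-{2-[methoxy(methyl)amino]-2-oxoethyl}pent-4-enoate
Conditions: NaOMe (0.2 equiv), MeOH, 0 °C → rt; AcOH quench
Reagents that add atoms: methanol, CO
Why: Base-catalysed transesterification of the acetal-lactone: methoxide adds to the activated ring carbonyl and the released hemiacetal alkoxide collapses with loss of the aldehyde, so the tertiary hydroxyl and the methyl ester appear together; C1 is not touched and the Weinreb amide is inert to catalytic methoxide at this temperature.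

Step 5
Reactants: 9; 10 vinylmagnesium bromide (CH2=CHMgBr)
Product: 12 methyl (2S)-2-allyl-2-hydroxy-4-oxohex-5-enoate, via magnesium hemiaminal chelate 11 (not isolated)
Conditions: CH2=CHMgBr (2.5 equiv), THF, −78 → −10 °C; inverse quench into cold 1 M HCl; used at once
Reagents that add atoms: vinylmagnesium bromide (10), C=C[Mg]Br
Why: Weinreb ketone synthesis: the first equivalent of Grignard reagent deprotonates the tertiary hydroxyl and the second adds to the amide to give chelate 11, which does not collapse until the acidic quench and so cannot take up a second vinyl group. The methyl ester, on a fully substituted carbon next to a magnesium alkoxide, is expected to react much more slowly, and quenching into acid protonates the released amine before it can add to the vinyl ketone.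

Step 6
Reactants: 12
Product: 13 methyl (2S,4R)-2-allyl-2,4-dihydroxyhex-5-enoate
Conditions: Me4N[BH(OAc)3] (5 equiv), MeCN/AcOH (1:1), −30 → −20 °C; aq. KNaC4H4O6 (sodium potassium tartrate)/NaHCO3 work-up at 0 °C; used without storage
Reagents that add atoms: none
Why: Hydroxyl-directed 1,3-anti reduction (Evans–Saksena): the tertiary hydroxyl exchanges for an acetate on boron and hydride is delivered intramolecularly (1,2-reduction of the enone) through a chair with the vinyl group equatorial. With the slimmer, planar ester axial and the allyl group equatorial on C1, the new C5–O bond is anti to O1 along the chain allyl–C1–C6–C5–vinyl, which is the (4R) carbinol. The reagent does not reduce ketones or esters without this delivery, and any C5 epimer is removed in step 8 because it cannot lactonise.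

Step 7
Reactants: 13
Product: 14 methyl (1S,5R)-1,5-dihydroxycyclohex-3-ene-1-carboxylate
Conditions: RuCl2(=CHPh)(PCy3)(H2IMes) (second-generation Grubbs catalyst, 3 mol %), 1,4-benzoquinone (10 mol %), CH2Cl2 (0.01 M), 40 °C, argon sparge; ethyl vinyl ether quench
Reagents that add atoms: none
Why: Ring-closing olefin metathesis by the metal-alkylidene/metallacyclobutane mechanism: loss of PCy3 gives the 14-electron benzylidene, which undergoes [2+2] cycloaddition and cycloreversion with the unhindered allyl terminus to place the ruthenium alkylidene on C3 and release styrene. The alkylidene then adds intramolecularly to the vinyl group on C5, and cycloreversion of the ruthenacyclobutane forms the C3=C4 bond, releases the cyclohexene and returns Ru=CH2, which carries the chain with loss of ethylene. The closest known reaction type is the ring-closing metathesis of 1,7-dienes bearing free tertiary and allylic hydroxyls to cyclohexenols with the same catalyst. The single ring, the six-membered carbocycle C1–C6, closes by joining the two internal alkene carbons C3 and C4, and the ring size allows only the cis alkene. No stereocentre is formed, and C1 and C5 are untouched because no bond at either centre takes part. The selectivity required is cyclisation over acyclic diene oligomerisation, which high dilution, the quaternary C1 (gem-disubstituent effect) and the irreversible loss of ethylene secure. The second requirement is that ruthenium hydrides do not isomerise the secondary allylic alcohol to a ketone; 1,4-benzoquinone as hydride scavenger, a short reaction time and the vinyl ether quench address this. The free allylic hydroxyl is expected to assist rather than hinder the second cycloaddition.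

Step 8
Reactants: 14
Product: 15 (1S,5R)-1-hydroxy-6-oxabicyclo[3.2.1]oct-3-en-7-one
Conditions: PPTS (10 mol %), toluene, 4 Å molecular sieves, 80 °C
Reagents that add atoms: none
Why: Acid-catalysed intramolecular transesterification (lactonisation) driven by removal of methanol; only a C5 hydroxyl cis to the ester can reach C7, so the step also purifies the C1/C5 relationship. The weak acid is chosen so that the reaction runs by acyl substitution with the C5–O bond intact, since ionisation of the allylic alcohol would pass through an allyl cation symmetric about C1.

Step 9
Reactants: 15
Product: 16 quinide (quinic acid 1,5-lactone), (1S,3R,4R,5R)-1,3,4-trihydroxy-6-oxabicyclo[3.2.1]octan-7-one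
Conditions: OsO4 (2 mol %), NMO (1.5 equiv), acetone/H2O (4:1), rt; NaHSO3 quench
Reagents that add atoms: osmium tetroxide, O=[Os](=O)(=O)=O; N-methylmorpholine N-oxide, C[N+]1([O-])CCOCC1; water, O
Why: Upjohn dihydroxylation: concerted [3+2] syn addition to the C3=C4 bond from the face remote from the O6–C7 lactone bridge, which places O3 and O4 cis to each other and trans to O5 as in 24. The product is the lactone of natural quinic acid, so its identity can be checked against material made from the natural acid.

Step 10
Reactants: 16
Product: 17 3,4-O-isopropylidenequinide, (1S,3R,4R,5R)-1-hydroxy-3,4-(isopropylidenedioxy)-6-oxabicyclo[3.2.1]octan-7-one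
Conditions: Me2C(OMe)2 (3 equiv), TsOH·H2O (5 mol %), acetone, rt; Et3N quench
Reagents that add atoms: 2,2-dimethoxypropane, COC(C)(C)OC
Why: Acid-catalysed transacetalisation; only the cis-vicinal O3/O4 pair can form a five-membered isopropylidene acetal on the bicycle, which leaves tertiary O1 as the single free hydroxyl.

Step 11
Reactants: 18 caffeic acid [(E)-3-(3,4-dihydroxyphenyl)prop-2-enoic acid]
Product: 19 (E)-3-(3,4-diacetoxyphenyl)prop-2-enoic acid
Conditions: Ac2O (3 equiv), pyridine, DMAP (cat.), 0 °C → rt; then H2O, aq. HCl work-up
Reagents that add atoms: acetic anhydride, CC(=O)OC(C)=O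
Why: O-Acetylation of both phenols under nucleophilic catalysis; the mixed anhydride formed at the carboxyl is hydrolysed in the aqueous work-up, and the acetates shield the catechol from oxidation and from self-acylation in the later steps.

Step 12
Reactants: 19
Product: 20 (E)-3-(3,4-diacetoxyphenyl)prop-2-enoyl chloride
Conditions: (COCl)2 (1.5 equiv), DMF (cat.), CH2Cl2, 0 °C → rt; evaporation
Reagents that add atoms: oxalyl chloride, O=C(Cl)C(=O)Cl
Why: Acid chloride formation through the chloroiminium (Vilsmeier-type) species from catalytic DMF and oxalyl chloride; the by-products are gases, and the aryl acetates and the (E)-alkene are unaffected.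

Step 13
Reactants: 17; 20
Product: 21 1-O-[(E)-3,4-diacetoxycinnamoyl]-3,4-O-isopropylidenequinide (1S,3R,4R,5R)
Conditions: 20 (1.5 equiv), pyridine, DMAP (0.3 equiv), CH2Cl2, rt → 40 °C
Reagents that add atoms: acid chloride 20, CC(=O)Oc1ccc(/C=C/C(Cl)=O)cc1OC(C)=O
Why: Nucleophile-catalysed acylation of a tertiary alcohol through the N-acylpyridinium ion of DMAP; the bridgehead position of O1 makes it more accessible than an ordinary tertiary hydroxyl, and no other hydroxyl is free.

Step 14
Reactants: 21
Product: 22 1-O-[(E)-3,4-diacetoxycinnamoyl]quinide (1S,3R,4R,5R)
Conditions: TFA/H2O (9:1), 0 °C; toluene co-evaporation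
Reagents that add atoms: none
Why: Acid-catalysed hydrolysis of the isopropylidene acetal; brief cold aqueous trifluoroacetic acid is expected to leave the aryl acetates, the tertiary cinnamate and the lactone intact, because none of them can ionise and their acyl hydrolysis is slow under these conditions.

Step 15
Reactants: 22; 20
Product: 23 1,3-bis-O-[(E)-3,4-diacetoxycinnamoyl]quinide (spatial arrangement as in 22; descriptors 1R,3R,4R,5R, the change at C1 being one of priority only)
Conditions: 20 (1.1 equiv), pyridine (3 equiv), CH2Cl2, −30 → 0 °C
Reagents that add atoms: acid chloride 20, CC(=O)Oc1ccc(/C=C/C(Cl)=O)cc1OC(C)=O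
Why: Regioselective O-acylation under kinetic control: in the lactone-locked chair O3 is equatorial and unhindered while O4 is axial and syn to the axial hydrogens on C2 and C6, so one equivalent of 20 at low temperature without DMAP is expected to esterify O3. Low temperature and a weak base also suppress O3→O4 migration.

Step 16
Reactants: 23
Product: 24 1,3-di-O-caffeoylquinic acid, (1R,3R,4S,5R)-1,3-bis{[(E)-3-(3,4-dihydroxyphenyl)prop-2-enoyl]oxy}-4,5-dihydroxycyclohexane-1-carboxylic acid
Conditions: 2 M aq. HCl/THF (1:3), rt, argon, dark; reversed-phase chromatography
Reagents that add atoms: water, O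
Why: Acid-catalysed acyl hydrolysis: the four aryl acetates and the strained bicyclic γ-lactone are expected to be cleaved much faster than the two conjugated cinnamate esters (one tertiary, one secondary), and acid, unlike base, does not promote acyl migration across the cis O3/O4 pair or oxidation of the catechols. Opening the lactone releases O5 and the C7 acid and lets the ring return to the chair with equatorial carboxyl.

Compound list

1 | L-malic acid, (2S)-2-hydroxybutanedioic acid | OC(=O)C[C@H](O)C(=O)O | starting material
2 | pivalaldehyde | CC(C)(C)C=O | starting material
3 | 2-[(2S,4S)-2-tert-butyl-5-oxo-1,3-dioxolan-4-yl]acetic acid | CC(C)(C)[C@@H]1OC(=O)[C@H](CC(=O)O)O1 | intermediate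
4 | allyl bromide | C=CCBr | starting material
5 | dilithium enolate of 3, dilithium (2S)-2-tert-butyl-5-(carboxylatomethyl)-1,3-dioxol-4-olate (not isolated) | CC(C)(C)[C@@H]1OC([O-])=C(CC(=O)[O-])O1.[Li+].[Li+] | intermediate
6 | 2-[(2S,4S)-4-allyl-2-tert-butyl-5-oxo-1,3-dioxolan-4-yl]acetic acid | CC(C)(C)[C@@H]1OC(=O)[C@@](CC(=O)O)(CC=C)O1 | intermediate
7 | N,O-dimethylhydroxylamine hydrochloride | CNOC.Cl | starting material
8 | 2-[(2S,4S)-4-allyl-2-tert-butyl-5-oxo-1,3-dioxolan-4-yl]-N-methoxy-N-methylacetamide | CC(C)(C)[C@@H]1OC(=O)[C@@](CC(=O)N(C)OC)(CC=C)O1 | intermediate
9 | methyl (2S)-2-hydroxy-2-{2-[methoxy(methyl)amino]-2-oxoethyl}pent-4-enoate | C=CC[C@@](O)(C(=O)OC)CC(=O)N(C)OC | intermediate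
10 | vinylmagnesium bromide | C=C[Mg]Br | starting material
11 | magnesium hemiaminal chelate, bis(bromomagnesium) alkoxide of methyl (2S)-2-allyl-2,4-dihydroxy-4-[methoxy(methyl)amino]hex-5-enoate, C4 undefined (not isolated) | C=CC[C@@](O[Mg]Br)(C(=O)OC)CC(O[Mg]Br)(C=C)N(C)OC | intermediate
12 | methyl (2S)-2-allyl-2-hydroxy-4-oxohex-5-enoate | C=CC[C@@](O)(C(=O)OC)CC(=O)C=C | intermediate
13 | methyl (2S,4R)-2-allyl-2,4-dihydroxyhex-5-enoate | C=CC[C@@](O)(C(=O)OC)C[C@@H](O)C=C | intermediate
14 | methyl (1S,5R)-1,5-dihydroxycyclohex-3-ene-1-carboxylate | C1[C@@](O)(C(=O)OC)C[C@@H](O)C=C1 | intermediate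
15 | (1S,5R)-1-hydroxy-6-oxabicyclo[3.2.1]oct-3-en-7-one | O[C@@]12CC=C[C@@H](C1)OC2=O | intermediate
16 | quinide, (1S,3R,4R,5R)-1,3,4-trihydroxy-6-oxabicyclo[3.2.1]octan-7-one | O[C@@]12C[C@@H](O)[C@@H](O)[C@@H](C1)OC2=O | intermediate
17 | 3,4-O-isopropylidenequinide (1S,3R,4R,5R) | O[C@@]12C[C@H]3OC(C)(C)O[C@H]3[C@@H](C1)OC2=O | intermediate
18 | caffeic acid | OC(=O)/C=C/c1ccc(O)c(O)c1 | starting material
19 | (E)-3-(3,4-diacetoxyphenyl)prop-2-enoic acid | CC(=O)Oc1ccc(/C=C/C(=O)O)cc1OC(C)=O | intermediate
20 | (E)-3-(3,4-diacetoxyphenyl)prop-2-enoyl chloride | CC(=O)Oc1ccc(/C=C/C(Cl)=O)cc1OC(C)=O | intermediate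
21 | 1-O-[(E)-3,4-diacetoxycinnamoyl]-3,4-O-isopropylidenequinide (1S,3R,4R,5R) | O=C(/C=C/c1ccc(OC(C)=O)c(OC(C)=O)c1)O[C@@]12C[C@H]3OC(C)(C)O[C@H]3[C@@H](C1)OC2=O | intermediate
22 | 1-O-[(E)-3,4-diacetoxycinnamoyl]quinide (1S,3R,4R,5R) | O=C(/C=C/c1ccc(OC(C)=O)c(OC(C)=O)c1)O[C@@]12C[C@@H](O)[C@@H](O)[C@@H](C1)OC2=O | intermediate
23 | 1,3-bis-O-[(E)-3,4-diacetoxycinnamoyl]quinide (1R,3R,4R,5R) | O=C(/C=C/c1ccc(OC(C)=O)c(OC(C)=O)c1)O[C@@]12C[C@@H](OC(=O)/C=C/c3ccc(OC(C)=O)c(OC(C)=O)c3)[C@@H](O)[C@@H](C1)OC2=O | intermediate
24 | 1,3-di-O-caffeoylquinic acid (1R,3R,4S,5R) | O=C(/C=C/c1ccc(O)c(O)c1)O[C@@H]1C[C@@](OC(=O)/C=C/c2ccc(O)c(O)c2)(C(=O)O)C[C@@H](O)[C@@H]1O | target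

Total step count: 16. Longest linear sequence: 14 steps (from 1 through steps 1–10 and 13–16); steps 11 and 12 form the side branch to 20.

Least certain steps

Step 7 (key step). Most likely to go wrong: closure of the open γ-hydroxy ester to a monocyclic lactone before or during the metathesis, and isomerisation of the secondary allylic alcohol to a ketone by ruthenium hydrides formed as the catalyst ages. Fallback, from 13 back to the route at 15: 13 is lactonised on purpose (PPTS, toluene) to (3S,5R)-3-allyl-3-hydroxy-5-vinyloxolan-2-one F1, in which allyl and vinyl are cis on the five-membered ring. The carbocycle is then closed on the lactone with the same ruthenium alkylidene in dilute solution, giving 15 directly. The order of the two ring closures is inverted and the allylic oxygen, now acylated, can no longer undergo redox isomerisation.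

Step 6. Most likely to go wrong: poor facial selectivity at C5, because the allyl group and the ester on C1 compete for the equatorial site of the delivery chair, or slow ligand exchange of the electron-poor tertiary hydroxyl on boron. Fallback, from 12 back to the route at 14: the enone 12 is cyclised first by ring-closing metathesis with the same catalyst to methyl (1S)-1-hydroxy-5-oxocyclohex-3-ene-1-carboxylate F2, kept cold and neutral because this β-hydroxy enone can dehydrate. The same Me4N[BH(OAc)3] reduction is then run on the ring, where the boron bound to O1 can reach the C5 carbonyl only from its own face, so the new hydroxyl must come out trans to O1, as in 14.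

Step 5. Most likely to go wrong: competing addition of the Grignard reagent to the methyl ester, and conjugate addition of the released amine or of the tertiary alkoxide to the vinyl ketone during quench. Fallback, from 6 back to the route at 12: 6 is opened with NaOMe (2.2 equiv) in MeOH to the half ester (3S)-3-hydroxy-3-(methoxycarbonyl)hex-5-enoic acid F3. F3 is converted with EtSH and EDC·HCl to the thioester methyl (2S)-2-[2-(ethylsulfanyl)-2-oxoethyl]-2-hydroxypent-4-enoate F4. F4 is coupled with Bu3SnCH=CH2 under neutral Liebeskind–Srogl-type conditions (Pd2(dba)3, P(2-furyl)3, CuO2PPh2 (copper diphenylphosphinate), THF, rt) to give 12 without any basic organometallic reagent.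

Step 15. Most likely to go wrong: insufficient site selectivity between O3 and O4, over-acylation, or acyl migration from O3 to O4. Fallback, from 22 back to the route at 23: 22 is heated with Bu2SnO (toluene/MeOH, water removal) to the 3,4-O-dibutylstannylene acetal of 22 F5, and F5 is treated with 20 at 0 °C. Stannylene acetals of cis-diols on six-membered rings are acylated at the equatorial oxygen, so the regiochemistry is set by tin activation and not by the small intrinsic rate difference.

Step 16. Most likely to go wrong: incomplete hydrolysis of the aryl acetates at an acidity mild enough to spare the caffeates, or partial loss or O3→O4 migration of a caffeoyl group during the long acid treatment. Fallback, from 23 back to the route at 24: the phenolic acetates are removed first under near-neutral conditions (NH4OAc, MeOH/H2O, rt, selective for aryl acetates) to give 1,3-di-O-[(E)-caffeoyl]quinide F6. The lactone of F6 is then opened in a separate, much shorter treatment with dilute aqueous HCl/THF.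

Further compounds

F1 | step 7 | (3S,5R)-3-allyl-3-hydroxy-5-vinyloxolan-2-one | C=CC[C@]1(O)C[C@H](C=C)OC1=O
F2 | step 6 | methyl (1S)-1-hydroxy-5-oxocyclohex-3-ene-1-carboxylate | C1[C@@](O)(C(=O)OC)CC(=O)C=C1
F3 | step 5 | (3S)-3-hydroxy-3-(methoxycarbonyl)hex-5-enoic acid | C=CC[C@@](O)(C(=O)OC)CC(=O)O
F4 | step 5 | methyl (2S)-2-[2-(ethylsulfanyl)-2-oxoethyl]-2-hydroxypent-4-enoate | C=CC[C@@](O)(C(=O)OC)CC(=O)SCC
F5 | step 15 | 3,4-O-dibutylstannylene acetal of 22 | O=C(/C=C/c1ccc(OC(C)=O)c(OC(C)=O)c1)O[C@@]12C[C@H]3O[Sn](CCCC)(CCCC)O[C@H]3[C@@H](C1)OC2=O
F6 | step 16 | 1,3-di-O-[(E)-caffeoyl]quinide | O=C(/C=C/c1ccc(O)c(O)c1)O[C@@]12C[C@@H](OC(=O)/C=C/c3ccc(O)c(O)c3)[C@@H](O)[C@@H](C1)OC2=O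
A1 | alternative 1 | (−)-quinic acid, (1S,3R,4S,5R)-1,3,4,5-tetrahydroxycyclohexane-1-carboxylic acid | O[C@@H]1C[C@@](O)(C(=O)O)C[C@@H](O)[C@@H]1O
A2 | alternative 1 | 3-O-[(E)-3,4-bis(methoxymethoxy)cinnamoyl]-4,5-O-(2,3-dimethoxybutane-2,3-diyl)-3,4,5-trihydroxycyclohexan-1-one (C3, C4, C5 as in A1) | COCOc1ccc(/C=C/C(=O)O[C@@H]2CC(=O)C[C@@H](O[C@](C)(OC)[C@@](C)(OC)O3)[C@@H]23)cc1OCOC
A3 | alternative 1 | (E)-3-[3,4-bis(methoxymethoxy)phenyl]prop-2-enoic acid | COCOc1ccc(/C=C/C(=O)O)cc1OCOC
A4 | alternative 1 | 1-isocyanocyclohexene | [C-]#[N+]C1=CCCCC1
A5 | alternative 1 | N-(cyclohex-1-en-1-yl)amide of 1,3-bis-O-[(E)-3,4-bis(methoxymethoxy)cinnamoyl]-4,5-O-(2,3-dimethoxybutane-2,3-diyl)quinic acid | COCOc1ccc(/C=C/C(=O)O[C@@H]2C[C@@](OC(=O)/C=C/c3ccc(OCOC)c(OCOC)c3)(C(=O)NC3=CCCCC3)C[C@@H](O[C@](C)(OC)[C@@](C)(OC)O4)[C@@H]24)cc1OCOC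
A6 | alternative 2 | 2-[(diethoxyphosphoryl)acetoxy]acrolein | C=C(C=O)OC(=O)CP(=O)(OCC)OCC
A7 | alternative 2 | buta-1,3-diene | C=CC=C
A8 | alternative 2 | (1S)-1-formylcyclohex-3-en-1-yl (diethoxyphosphoryl)acetate | C1C[C@@](OC(=O)CP(=O)(OCC)OCC)(C=O)CC=C1
A9 | alternative 2 | (1S,5R)-7-oxo-6-oxabicyclo[3.2.1]oct-3-en-1-yl (diethoxyphosphoryl)acetate | CCOP(=O)(OCC)CC(=O)O[C@@]12CC=C[C@@H](C1)OC2=O
A10 | alternative 3 | D-tartaric acid, (2S,3S)-2,3-dihydroxybutanedioic acid | OC(=O)[C@@H](O)[C@H](O)C(=O)O
A11 | alternative 3 | tert-butyl 3-[(4R,5S)-5-acetyl-2,2-dimethyl-1,3-dioxolan-4-yl]-2-oxopropanoate | CC(=O)[C@H]1OC(C)(C)O[C@@H]1CC(=O)C(=O)OC(C)(C)C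
A12 | alternative 3 | tert-butyl 3-dehydro-4,5-O-isopropylidenequinate | O=C1C[C@@](O)(C(=O)OC(C)(C)C)C[C@@H](OC(C)(C)O2)[C@@H]12
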